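The synthesis rests on disconnecting C5–C6. C6 is an allylic carbinol carbon bonded to the trisubstituted C4=C5 alkene and γ to the C12 carboxyl, so a C5 alkenylchromium, generated from a geometrically pure iodide, adding to a C6 aldehyde (Nozaki–Hiyama–Kishi) closes the ten-membered carbocycle, creates the C6 stereocentre and supplies the alkoxide that closes the γ-lactone ring onto the C12 methyl ester in the same flask. The precursor is an acyclic C5 iodoalkene/C6 aldehyde with C7–C9 already configured and C14 masked as an acetal; its aldehyde is unveiled from a vinyl group only in the preceding step, so neither a γ-hydroxy ester nor the β-alkoxy aldehyde has to be stored.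

Key step: step 17

Remark on notation: atoms carry germacrane numbers (ring C1–C10, lactone carbons C11–C13, C14 on C10, C15 on C4); TBSO = tert-butyldimethylsilyloxy, PMBO = 4-methoxybenzyloxy.
Assumption (step 7): the antipode of the Trost ligand that delivers the 2S ether is used; the reaction is known to give either enantiomer according to the ligand.

Step 1
Reactants: 1 tert-butyldimethyl(prop-2-yn-1-yloxy)silane; 2 2-(2-bromoethyl)-1,3-dioxolane
Product: 6 tert-butyl{[(2E)-2-[2-(1,3-dioxolan-2-yl)ethyl]-3-iodoprop-2-en-1-yl]oxy}dimethylsilane, via Grignard reagent 3 (not isolated), via alkylcopper 4 (not isolated), via alkenylcopper 5 (not isolated)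
Conditions: 2, Mg, Et2O, rt; CuBr·SMe2, Et2O/Me2S, −45 °C; 1, −45 to −20 °C; I2, −60 to 0 °C
Reagents that add atoms: iodine, [I][I]
Why: Normant syn-carbocupration of the terminal alkyne by an alkylcopper–MgBr2 reagent in ether should put the chain on C4 and copper on C5 cis to it, and iodinolysis of the alkenylcopper with retention fixes the iodoalkene geometry (iodine cis to C3) that the ring closure needs.

Step 2
Reactants: 6 iodoalkene
Product: 8 tert-butyl{[(2E)-2-[2-(1,3-dioxolan-2-yl)ethyl]-3-(trimethylsilyl)prop-2-en-1-yl]oxy}dimethylsilane, via alkenyllithium 7 (not isolated)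
Conditions: t-BuLi (2.1 equiv), Et2O, −78 °C; Me3SiCl, −78 °C to rt
Reagents that add atoms: chlorotrimethylsilane, C[Si](C)(C)Cl
Why: Iodine–lithium exchange with retention of alkene geometry followed by C-silylation masks C5 as a vinylsilane that is inert to the organolithium chemistry of step 13.

Step 3
Reactants: 8 vinylsilane acetal
Product: 9 (4E)-4-(TBSOCH2)-5-(trimethylsilyl)pent-4-enal
Conditions: PPTS, acetone/H2O (10:1), 55 °C
Reagents that add atoms: water, O
Why: Acid-catalysed acetal hydrolysis of the dioxolane under pyridinium buffering should leave the primary TBS ether and the vinylsilane untouched.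

Step 4
Reactants: 10 (triphenylphosphoranylidene)acetaldehyde
Product: 12 bromo(triphenylphosphoranylidene)acetaldehyde, via bromophosphonium bromide 11 (not isolated)
Conditions: Br2, CH2Cl2, −78 to 0 °C; Et3N
Reagents that add atoms: bromine, BrBr
Why: C-Bromination of a stabilised ylide followed by deprotonation of the phosphonium salt is the standard halogenation route to α-halo formyl ylides.

Step 5
Reactants: 9 aldehyde; 12 bromo ylide
Product: 13 (2Z,6E)-2-bromo-6-(TBSOCH2)-7-(trimethylsilyl)hepta-2,6-dienal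
Conditions: toluene, 80 °C
Reagents that add atoms: none
Why: Wittig olefination with a formyl-stabilised ylide places the chain trans to the formyl group and cis to bromine, which is the C1=C10 geometry of the target (C2 trans to C14).

Step 6
Reactants: 13 bromoenal
Product: 14 [(1E,5Z)-6-bromo-7,7-dimethoxy-2-(TBSOCH2)hepta-1,5-dien-1-yl]trimethylsilane
Conditions: HC(OMe)3, PPTS (cat.), MeOH, 0 °C to rt
Reagents that add atoms: trimethyl orthoformate, COC(OC)OC
Why: Acid-catalysed acetalisation with the orthoformate as water scavenger masks C14 and removes the electrophilic carbonyl before bromine–lithium exchange.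

Step 7
Reactants: 15 2-ethenyloxirane (racemic); 16 (4-methoxyphenyl)methanol
Product: 17 (2S)-2-(PMBO)but-3-en-1-ol
Conditions: Pd2(dba)3·CHCl3 (1 mol%), Trost ligand (DACH-phenyl, 3 mol%), BEt3 (1 mol%), CH2Cl2, rt
Reagents that add atoms: none
Why: Pd-catalysed dynamic kinetic asymmetric allylic etherification (Trost asymmetric allylic alkylation with a borate-activated alcohol) captures the interconverting π-allyl complexes of the racemic epoxide at the branched carbon, and the chiral ligand sets the C8 stereocentre.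

Step 8
Reactants: 17 alcohol; 18 prop-2-enoyl chloride
Product: 19 (2S)-2-(PMBO)but-3-en-1-yl prop-2-enoate
Conditions: Et3N, CH2Cl2, −20 to 0 °C
Reagents that add atoms: none
Why: O-Acylation of the primary alcohol by the acid chloride under amine base (esterification) is straightforward and does not touch C8.

Step 9
Reactants: 19 acrylate
Product: 20 (5S)-5-(PMBO)-5,6-dihydro-2H-pyran-2-one
Conditions: second-generation Grubbs catalyst (3 mol%), CH2Cl2 (0.01 M), 40 °C
Reagents that add atoms: none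
Why: Ring-closing olefin metathesis of the acrylate with the terminal alkene, driven by loss of ethene, gives the six-membered unsaturated lactone that will relay C8 to C7.

Step 10
Reactants: 20 unsaturated lactone; 21 ethenylmagnesium bromide
Product: 22 (4S,5S)-4-ethenyl-5-(PMBO)oxan-2-one (4,5-trans)
Conditions: CuBr·SMe2 (10 mol%), THF/Me2S, −78 to −40 °C; aq. NH4Cl
Reagents that add atoms: none
Why: Copper-catalysed conjugate addition of the vinyl Grignard reagent occurs anti to the adjacent C8 ether on the half-chair lactone, so the 4,5-trans product sets C7 from C8 with the 7,8-relationship of the target.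

Step 11
Reactants: 22 lactone
Product: 23 methyl (3S,4S)-3-ethenyl-5-hydroxy-4-(PMBO)pentanoate
Conditions: NaOMe (0.1 equiv), MeOH, 0 °C; AcOH (0.1 equiv), concentrate cold
Reagents that add atoms: methanol, CO
Why: Base-catalysed transesterification in methanol opens the δ-lactone to the C12 methyl ester and frees the primary C9 hydroxyl, which is oxidised without delay to forestall relactonisation.

Step 12
Reactants: 23 hydroxy ester
Product: 24 methyl (3S,4S)-3-ethenyl-4-(PMBO)-5-oxopentanoate
Conditions: Dess–Martin periodinane, NaHCO3, CH2Cl2, 0 °C to rt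
Reagents that add atoms: none
Why: Dess–Martin oxidation of the primary alcohol under bicarbonate buffering should give the α-alkoxy aldehyde without epimerising C8, and the aldehyde is used crude.

Step 13
Reactants: 14 alkenyl bromide; 24 aldehyde
Product: 27 methyl (3S,4S,5S,6E,10E)-6-(dimethoxymethyl)-3-ethenyl-5-hydroxy-4-(PMBO)-10-(TBSOCH2)-11-(trimethylsilyl)undeca-6,10-dienoate, via alkenyllithium 25 (not isolated), via alkenylmagnesium bromide 26 (not isolated)
Conditions: 14 (1.3 equiv), t-BuLi (2.6 equiv), Et2O, −78 °C; MgBr2·OEt2, −78 °C; 24, CH2Cl2, −78 °C; aq. NH4Cl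
Reagents that add atoms: none
Why: Bromine–lithium exchange with retention, transmetalation to magnesium and Cram-chelate-controlled 1,2-addition, in which magnesium bridges the aldehyde oxygen and the C8 PMB ether oxygen so that the alkenyl group attacks the face away from the C7 branch, should give the 8,9-syn (9S) carbinol.

Step 14
Reactants: 27 allylic alcohol
Product: 28 methyl (3S,4S,5S,6E,10E)-5-(TBSO)-6-(dimethoxymethyl)-3-ethenyl-4-(PMBO)-10-(TBSOCH2)-11-(trimethylsilyl)undeca-6,10-dienoate
Conditions: TBSOTf, 2,6-lutidine, CH2Cl2, −78 °C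
Reagents that add atoms: tert-butyldimethylsilyl trifluoromethanesulfonate, CC(C)(C)[Si](C)(C)OS(=O)(=O)C(F)(F)F
Why: Silyl ether formation with the silyl triflate at low temperature is fast enough for the hindered C9 hydroxyl to outrun both δ-lactonisation onto the ester and ionisation of the acetal.

Step 15
Reactants: 28 vinylsilane
Product: 29 methyl (3S,4S,5S,6E,10E)-5-(TBSO)-6-(dimethoxymethyl)-3-ethenyl-11-iodo-4-(PMBO)-10-(TBSOCH2)undeca-6,10-dienoate
Conditions: N-iodosuccinimide (1.3 equiv), 2,6-lutidine, (CF3)2CHOH, 0 °C, short reaction time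
Reagents that add atoms: N-iodosuccinimide, O=C1CCC(=O)N1I
Why: ipso-Iododesilylation through a β-silyl cation should proceed with retention in the fluorinated alcohol, the 2,2-disubstituted vinylsilane being far more nucleophilic than the terminal vinyl group, the hindered C1=C10 alkene or the anisyl ring.

Step 16
Reactants: 29 iodoalkene
Product: 31 methyl (3R,4S,5S,6E,10E)-5-(TBSO)-6-(dimethoxymethyl)-3-formyl-11-iodo-4-(PMBO)-10-(TBSOCH2)undeca-6,10-dienoate, via diol 30 (not isolated)
Conditions: OsO4 (2 mol%), NaIO4 (4 equiv), 2,6-lutidine, dioxane/H2O (3:1), 0 °C to rt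
Reagents that add atoms: sodium periodate (terminal oxidant, its oxygen reaches C6 through OsO4), [Na+].[O-][I](=O)(=O)=O
Why: In this Lemieux–Johnson oxidation OsO4 should dihydroxylate the unhindered monosubstituted alkene in preference to the iodine-deactivated C4=C5 and the hindered, doubly allylically oxygenated C1=C10 alkene, and periodate cleaves diol 30 as it forms, so the C6 aldehyde appears without a γ-hydroxy ester accumulating and without touching C7.

Step 17
Reactants: 31 iodoalkene aldehyde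
Product: 34 (3aS,4S,5S,6E,10E,11aR)-5-(TBSO)-6-(dimethoxymethyl)-4-(PMBO)-10-(TBSOCH2)-3a,4,5,8,9,11a-hexahydrocyclodeca[b]furan-2(3H)-one, via alkenylchromium 32 (not isolated), via chromium alkoxide 33 (not isolated)
Conditions: CrCl2 (10 equiv), NiCl2 (1 mol% of the CrCl2), DMSO/THF (3:1), 0.003 M, slow addition of 31, rt; aq. NH4Cl
Reagents that add atoms: none
Why: Zerovalent nickel (formed from NiCl2 and CrCl2) inserts into the C5–I bond with retention, transmetalation gives alkenylchromium 32, and this adds to the C6 aldehyde; the trivalent chromium alkoxide 33 then attacks the C12 methyl ester and expels methoxide. The closest known reaction type is the intramolecular Nozaki–Hiyama–Kishi coupling of alkenyl iodides with aldehydes to medium-ring allylic alcohols, followed by lactonisation of a γ-alkoxide ester. The ten-membered carbocycle closes by 10-exo-trig carbonyl addition (C5 onto C6) and the lactone ring by 5-exo-trig acyl substitution (O6 onto C12). The new C6 stereocentre is controlled by C7: Felkin–Anh attack anti to the C8 branch, reinforced by the 1,3-anti preference of the C8 ether, should give 6R and hence the trans-fused lactone. The step needs chemoselectivity for the aldehyde, secured by the low basicity and nucleophilicity of organochromium reagents (ester, acetal, epimerisable C7 and β-alkoxy group are spared), and ring closure over oligomerisation, secured by slow addition at high dilution and by the two ring-cis trisubstituted alkenes that fold the chain.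

Step 18
Reactants: 34 lactone
Product: 38 (3aS,4S,5S,6E,10E,11aR)-5-(TBSO)-6-(dimethoxymethyl)-3-methylidene-4-(PMBO)-10-(TBSOCH2)-3a,4,5,8,9,11a-hexahydrocyclodeca[b]furan-2(3H)-one, via lithium enolate 35 (not isolated), via Mannich base 36 (not isolated), via ammonium iodide 37 (not isolated)
Conditions: LDA, THF, −78 °C; CH2=NMe2+ I−, −78 °C to rt; iodomethane, rt; DBU, rt
Reagents that add atoms: dimethylmethyleneiminium iodide (Eschenmoser's salt), C=[N+](C)C.[I-]
Why: α-Methylenation of the lactone by Mannich reaction of its lithium enolate with Eschenmoser's salt, exhaustive N-methylation and base-induced E1cB loss of trimethylamine makes C11 sp2, so no stereocentre is at stake.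

Step 19
Reactants: 38 PMB ether
Product: 39 (3aR,4S,5S,6E,10E,11aR)-5-(TBSO)-6-(dimethoxymethyl)-4-hydroxy-3-methylidene-10-(TBSOCH2)-3a,4,5,8,9,11a-hexahydrocyclodeca[b]furan-2(3H)-one (3a descriptor changes by priority only)
Conditions: DDQ, CH2Cl2/pH 7 phosphate buffer (10:1), 0 °C
Reagents that add atoms: none
Why: Oxidative PMB ether cleavage by DDQ (benzylic hydride abstraction, then hydrolysis of the oxocarbenium ion) in buffered wet CH2Cl2 should spare the silyl ethers, the acetal and the α-methylene lactone.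

Step 20
Reactants: 39 C8 alcohol; 40 (2S)-2-methylbutanoic acid
Product: 41 (3aS,4S,5S,6E,10E,11aR)-5-(TBSO)-6-(dimethoxymethyl)-3-methylidene-2-oxo-10-(TBSOCH2)-2,3,3a,4,5,8,9,11a-octahydrocyclodeca[b]furan-4-yl (2S)-2-methylbutanoate
Conditions: DCC, DMAP (0.3 equiv), CH2Cl2, 0 °C to rt
Reagents that add atoms: none
Why: Steglich esterification (carbodiimide activation with acyl transfer by DMAP) acylates the C8 hydroxyl, and the low temperature with sub-stoichiometric DMAP keeps the α-stereocentre of the acid from epimerising.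

Step 21
Reactants: 41 protected ester
Product: 42 (3aS,4S,5S,6E,10E,11aR)-6-formyl-5-hydroxy-10-(hydroxymethyl)-3-methylidene-2-oxo-2,3,3a,4,5,8,9,11a-octahydrocyclodeca[b]furan-4-yl (2S)-2-methylbutanoate (target)
Conditions: HF (48% aq.), MeCN, 0 °C to rt
Reagents that add atoms: water, O
Why: Global acidic deprotection, combining fluoride-assisted cleavage of both TBS ethers with hydrolysis of the allylic dimethyl acetal to the conjugated C14 aldehyde, is mild enough for the ester, the allylic alcohols and the α-methylene lactone.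

Compound list
1 | tert-butyldimethyl(prop-2-yn-1-yloxy)silane | C#CCO[Si](C)(C)C(C)(C)C | starting material
2 | 2-(2-bromoethyl)-1,3-dioxolane | BrCCC1OCCO1 | starting material
3 | [2-(1,3-dioxolan-2-yl)ethyl]magnesium bromide | Br[Mg]CCC1OCCO1 | intermediate
4 | [2-(1,3-dioxolan-2-yl)ethyl]copper (MgBr2 complex) | [Cu]CCC1OCCO1 | intermediate
5 | (E)-alkenylcopper, copper on C5 cis to the C3 chain | [Cu]/C=C(/CO[Si](C)(C)C(C)(C)C)CCC1OCCO1 | intermediate
6 | tert-butyl{[(2E)-2-[2-(1,3-dioxolan-2-yl)ethyl]-3-iodoprop-2-en-1-yl]oxy}dimethylsilane | I/C=C(/CO[Si](C)(C)C(C)(C)C)CCC1OCCO1 | intermediate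
7 | alkenyllithium from 6 (lithium in place of iodine, geometry retained) | [Li]/C=C(/CO[Si](C)(C)C(C)(C)C)CCC1OCCO1 | intermediate
8 | tert-butyl{[(2E)-2-[2-(1,3-dioxolan-2-yl)ethyl]-3-(trimethylsilyl)prop-2-en-1-yl]oxy}dimethylsilane | C[Si](C)(C)/C=C(/CO[Si](C)(C)C(C)(C)C)CCC1OCCO1 | intermediate
9 | (4E)-4-(TBSOCH2)-5-(trimethylsilyl)pent-4-enal | C[Si](C)(C)/C=C(/CO[Si](C)(C)C(C)(C)C)CCC=O | intermediate
10 | (triphenylphosphoranylidene)acetaldehyde | O=CC=P(c1ccccc1)(c1ccccc1)c1ccccc1 | starting material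
11 | (1-bromo-2-oxoethyl)triphenylphosphonium bromide | O=CC(Br)[P+](c1ccccc1)(c1ccccc1)c1ccccc1.[Br-] | intermediate
12 | bromo(triphenylphosphoranylidene)acetaldehyde | O=CC(Br)=P(c1ccccc1)(c1ccccc1)c1ccccc1 | intermediate
13 | (2Z,6E)-2-bromo-6-(TBSOCH2)-7-(trimethylsilyl)hepta-2,6-dienal | C[Si](C)(C)/C=C(/CO[Si](C)(C)C(C)(C)C)CC/C=C(/C=O)Br | intermediate
14 | [(1E,5Z)-6-bromo-7,7-dimethoxy-2-(TBSOCH2)hepta-1,5-dien-1-yl]trimethylsilane | C[Si](C)(C)/C=C(/CO[Si](C)(C)C(C)(C)C)CC/C=C(/C(OC)OC)Br | intermediate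
15 | 2-ethenyloxirane (racemic) | C=CC1CO1 | starting material
16 | (4-methoxyphenyl)methanol | COc1ccc(CO)cc1 | starting material
17 | (2S)-2-(PMBO)but-3-en-1-ol | OC[C@@H](OCc1ccc(OC)cc1)C=C | intermediate
18 | prop-2-enoyl chloride | C=CC(=O)Cl | starting material
19 | (2S)-2-(PMBO)but-3-en-1-yl prop-2-enoate | C=CC(=O)OC[C@@H](OCc1ccc(OC)cc1)C=C | intermediate
20 | (5S)-5-(PMBO)-5,6-dihydro-2H-pyran-2-one | O=C1OC[C@@H](OCc2ccc(OC)cc2)C=C1 | intermediate
21 | ethenylmagnesium bromide | C=C[Mg]Br | starting material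
22 | (4S,5S)-4-ethenyl-5-(PMBO)oxan-2-one (trans) | O=C1OC[C@@H](OCc2ccc(OC)cc2)[C@H](C=C)C1 | intermediate
23 | methyl (3S,4S)-3-ethenyl-5-hydroxy-4-(PMBO)pentanoate | OC[C@@H](OCc1ccc(OC)cc1)[C@H](C=C)CC(=O)OC | intermediate
24 | methyl (3S,4S)-3-ethenyl-4-(PMBO)-5-oxopentanoate | O=C[C@@H](OCc1ccc(OC)cc1)[C@H](C=C)CC(=O)OC | intermediate
25 | alkenyllithium from 14 (lithium on C10, cis to C2) | C[Si](C)(C)/C=C(/CO[Si](C)(C)C(C)(C)C)CC/C=C(/C(OC)OC)[Li] | intermediate
26 | alkenylmagnesium bromide from 25 | C[Si](C)(C)/C=C(/CO[Si](C)(C)C(C)(C)C)CC/C=C(/C(OC)OC)[Mg]Br | intermediate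
27 | methyl (3S,4S,5S,6E,10E)-6-(dimethoxymethyl)-3-ethenyl-5-hydroxy-4-(PMBO)-10-(TBSOCH2)-11-(trimethylsilyl)undeca-6,10-dienoate | C[Si](C)(C)/C=C(/CO[Si](C)(C)C(C)(C)C)CC/C=C(/C(OC)OC)[C@H](O)[C@@H](OCc1ccc(OC)cc1)[C@H](C=C)CC(=O)OC | intermediate
28 | C9 TBS ether of 27 | C[Si](C)(C)/C=C(/CO[Si](C)(C)C(C)(C)C)CC/C=C(/C(OC)OC)[C@H](O[Si](C)(C)C(C)(C)C)[C@@H](OCc1ccc(OC)cc1)[C@H](C=C)CC(=O)OC | intermediate
29 | methyl (3S,4S,5S,6E,10E)-5-(TBSO)-6-(dimethoxymethyl)-3-ethenyl-11-iodo-4-(PMBO)-10-(TBSOCH2)undeca-6,10-dienoate | I/C=C(/CO[Si](C)(C)C(C)(C)C)CC/C=C(/C(OC)OC)[C@H](O[Si](C)(C)C(C)(C)C)[C@@H](OCc1ccc(OC)cc1)[C@H](C=C)CC(=O)OC | intermediate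
30 | 3-(1,2-dihydroxyethyl) analogue of 29 (both carbinol epimers) | I/C=C(/CO[Si](C)(C)C(C)(C)C)CC/C=C(/C(OC)OC)[C@H](O[Si](C)(C)C(C)(C)C)[C@@H](OCc1ccc(OC)cc1)[C@H](C(O)CO)CC(=O)OC | intermediate
31 | methyl (3R,4S,5S,6E,10E)-5-(TBSO)-6-(dimethoxymethyl)-3-formyl-11-iodo-4-(PMBO)-10-(TBSOCH2)undeca-6,10-dienoate | I/C=C(/CO[Si](C)(C)C(C)(C)C)CC/C=C(/C(OC)OC)[C@H](O[Si](C)(C)C(C)(C)C)[C@@H](OCc1ccc(OC)cc1)[C@@H](CC(=O)OC)C=O | intermediate
32 | C5 alkenylchromium dichloride from 31 | Cl[Cr](Cl)/C=C(/CO[Si](C)(C)C(C)(C)C)CC/C=C(/C(OC)OC)[C@H](O[Si](C)(C)C(C)(C)C)[C@@H](OCc1ccc(OC)cc1)[C@@H](CC(=O)OC)C=O | intermediate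
33 | dichlorochromium C6 alkoxide of the ten-membered hydroxy ester (6R) | Cl[Cr](Cl)O[C@@H]1/C=C(/CO[Si](C)(C)C(C)(C)C)CC/C=C(/C(OC)OC)[C@H](O[Si](C)(C)C(C)(C)C)[C@@H](OCc2ccc(OC)cc2)[C@H]1CC(=O)OC | intermediate
34 | (3aS,4S,5S,6E,10E,11aR)-5-(TBSO)-6-(dimethoxymethyl)-4-(PMBO)-10-(TBSOCH2)-3a,4,5,8,9,11a-hexahydrocyclodeca[b]furan-2(3H)-one | C1C(=O)O[C@@H]2/C=C(/CO[Si](C)(C)C(C)(C)C)CC/C=C(/C(OC)OC)[C@H](O[Si](C)(C)C(C)(C)C)[C@@H](OCc3ccc(OC)cc3)[C@@H]12 | intermediate
35 | lithium enolate of 34 | C1=C(O[Li])O[C@@H]2/C=C(/CO[Si](C)(C)C(C)(C)C)CC/C=C(/C(OC)OC)[C@H](O[Si](C)(C)C(C)(C)C)[C@@H](OCc3ccc(OC)cc3)[C@@H]12 | intermediate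
36 | 3-[(dimethylamino)methyl] derivative of 34 (C11 epimers) | CN(C)CC1C(=O)O[C@@H]2/C=C(/CO[Si](C)(C)C(C)(C)C)CC/C=C(/C(OC)OC)[C@H](O[Si](C)(C)C(C)(C)C)[C@@H](OCc3ccc(OC)cc3)[C@@H]12 | intermediate
37 | trimethylammonium iodide of 36 | C[N+](C)(C)CC1C(=O)O[C@@H]2/C=C(/CO[Si](C)(C)C(C)(C)C)CC/C=C(/C(OC)OC)[C@H](O[Si](C)(C)C(C)(C)C)[C@@H](OCc3ccc(OC)cc3)[C@@H]12.[I-] | intermediate
38 | 3-methylidene derivative of 34 (3aS,4S,5S,6E,10E,11aR) | C=C1C(=O)O[C@@H]2/C=C(/CO[Si](C)(C)C(C)(C)C)CC/C=C(/C(OC)OC)[C@H](O[Si](C)(C)C(C)(C)C)[C@@H](OCc3ccc(OC)cc3)[C@@H]12 | intermediate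
39 | (3aR,4S,5S,6E,10E,11aR)-5-(TBSO)-6-(dimethoxymethyl)-4-hydroxy-3-methylidene-10-(TBSOCH2)-3a,4,5,8,9,11a-hexahydrocyclodeca[b]furan-2(3H)-one | C=C1C(=O)O[C@@H]2/C=C(/CO[Si](C)(C)C(C)(C)C)CC/C=C(/C(OC)OC)[C@H](O[Si](C)(C)C(C)(C)C)[C@@H](O)[C@@H]12 | intermediate
40 | (2S)-2-methylbutanoic acid | CC[C@H](C)C(=O)O | starting material
41 | (3aS,4S,5S,6E,10E,11aR)-5-(TBSO)-6-(dimethoxymethyl)-3-methylidene-2-oxo-10-(TBSOCH2)-2,3,3a,4,5,8,9,11a-octahydrocyclodeca[b]furan-4-yl (2S)-2-methylbutanoate | C=C1C(=O)O[C@@H]2/C=C(/CO[Si](C)(C)C(C)(C)C)CC/C=C(/C(OC)OC)[C@H](O[Si](C)(C)C(C)(C)C)[C@@H](OC(=O)[C@@H](C)CC)[C@@H]12 | intermediate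
42 | (3aS,4S,5S,6E,10E,11aR)-6-formyl-5-hydroxy-10-(hydroxymethyl)-3-methylidene-2-oxo-2,3,3a,4,5,8,9,11a-octahydrocyclodeca[b]furan-4-yl (2S)-2-methylbutanoate | C=C1C(=O)O[C@@H]2/C=C(/CO)CC/C=C(/C=O)[C@H](O)[C@@H](OC(=O)[C@@H](C)CC)[C@@H]12 | target

Total step count: 21 steps.
Longest linear sequence: 15 steps (steps 7–12, then 13–21, from 15 and 16).

Steps most likely to fail

Step 17. The alkenylchromium may attack the wrong face of the C6 aldehyde if the folded chain overrides the Felkin–Anh preference, so that the C6 epimer forms and lactonises to the cis-fused lactone. The fallback fixes C6 by inversion instead of by facial control. It sets out from 31: ring closure under the step 17 conditions would then deliver the cis-fused C6-epimeric lactone F1, which LiOH in THF/H2O opens to the seco hydroxy acid F2. Intramolecular Mitsunobu lactonisation of F2 (PPh3, DIAD, toluene, 0 °C) closes the γ-lactone with inversion at C6 and comes back to the route at 34.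

Step 13. Chelation may be incomplete, the hindered alkenylmagnesium reagent reacting through an open Felkin-type transition state, which erodes facial selectivity at C9 and leaves the C9 epimer F3 beside 27. The fallback replaces substrate-controlled addition by reagent-controlled reduction. It sets out from the mixture of 27 and the C9 epimer F3: Dess–Martin oxidation converges both on the C9 ketone F4, and Corey–Bakshi–Shibata reduction (oxazaborolidine antipode matched to the 9S carbinol, catecholborane, toluene, −78 °C) comes back to the route at 27.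

Step 1. The alkylcopper may add with reversed regiochemistry (copper on C4, then β-elimination of the silyloxide to an allene), or the acetal-bearing Grignard reagent may decompose before it reaches copper. The fallback takes the alkene geometry from a decarboxylative elimination instead of a carbometalation. It sets out from 2, which alkylates diethyl malonate (NaH, THF) to give diethyl [2-(1,3-dioxolan-2-yl)ethyl]propanedioate F5. Iodoform and NaH in refluxing Et2O give the diiodomethyl malonate F6. KOH in aqueous ethanol at reflux brings about saponification, decarboxylation and loss of iodide to give the E iodoacrylic acid F7, with iodine cis to the chain. LiAlH4 in Et2O at 0 °C reduces it to the allylic alcohol F8, and TBSCl with imidazole in DMF comes back to the route at 6.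

Further compounds
F1 | step 17 | C6 epimer of 34 (cis-fused lactone) | C1C(=O)O[C@H]2/C=C(/CO[Si](C)(C)C(C)(C)C)CC/C=C(/C(OC)OC)[C@H](O[Si](C)(C)C(C)(C)C)[C@@H](OCc3ccc(OC)cc3)[C@@H]12
F2 | step 17 | seco hydroxy acid from F1 (C6 hydroxyl, C12 carboxylic acid) | O[C@H]1/C=C(/CO[Si](C)(C)C(C)(C)C)CC/C=C(/C(OC)OC)[C@H](O[Si](C)(C)C(C)(C)C)[C@@H](OCc2ccc(OC)cc2)[C@H]1CC(=O)O
F3 | step 13 | C9 epimer of 27 | C[Si](C)(C)/C=C(/CO[Si](C)(C)C(C)(C)C)CC/C=C(/C(OC)OC)[C@@H](O)[C@@H](OCc1ccc(OC)cc1)[C@H](C=C)CC(=O)OC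
F4 | step 13 | C9 ketone (enone) from 27 and F3 | C[Si](C)(C)/C=C(/CO[Si](C)(C)C(C)(C)C)CC/C=C(/C(OC)OC)C(=O)[C@@H](OCc1ccc(OC)cc1)[C@H](C=C)CC(=O)OC
F5 | step 1 | diethyl [2-(1,3-dioxolan-2-yl)ethyl]propanedioate | CCOC(=O)C(CCC1OCCO1)C(=O)OCC
F6 | step 1 | diethyl (diiodomethyl)[2-(1,3-dioxolan-2-yl)ethyl]propanedioate | CCOC(=O)C(CCC1OCCO1)(C(I)I)C(=O)OCC
F7 | step 1 | (2E)-2-[2-(1,3-dioxolan-2-yl)ethyl]-3-iodoprop-2-enoic acid | I/C=C(/C(=O)O)CCC1OCCO1
F8 | step 1 | (2E)-2-[2-(1,3-dioxolan-2-yl)ethyl]-3-iodoprop-2-en-1-ol | I/C=C(/CO)CCC1OCCO1
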